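A direct plan would make ring C first and ring A last.
An enaminone of ethyl 4-(benzyloxy)-3-oxobutanoate would be benzoylated and closed to pyranone ester A1, and A1 would be hydrolysed, converted into its acid chloride and, with Na2Cr(CO)5 and then Me3OBF4, into the methoxycarbene complex of zerovalent chromium A2.
A Dötz benzannulation of A2 with methoxyacetylene would close ring A to 3-(benzyloxy)-8-hydroxy-5,7-dimethoxyflavone A3, butanoylation would give ester A4, and BCl3 would remove the benzyl group and the C5 methyl group.
Its weakest steps would be the following.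
The benzannulation that closes ring A would leave the ring closure to chance: it depends on the orientation of the ynol ether, on CO insertion into a carbene stabilised by two donors and on cyclisation onto an electron-poor pyranone carbon, and it needs a volatile, unstable alkyne and stoichiometric chromium.
The run-up from the pyranone ester to the carbene complex would spend several functional-group steps with no gain in skeleton, and the acylchromate would have to be O-methylated beside a pyranone carbonyl that can also be methylated.
The final Lewis-acid cleavage of two ethers would be the step least welcome on late material: BCl3 would have to cleave one benzyl and one of two methyl ethers and spare an aryl ester.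

The retrosynthesis cuts the ester bond at O8, then the O1–C8a bond of ring C, then the C2–C3 bond (benzoylation of an α-benzyloxy ketone) and the C4–C4a bond (aryllithium plus Weinreb amide).
Ring A is bought complete as 1,2,3,5-tetramethoxybenzene, and ring C is closed last, on a quinone.
The feature that allows this: on ring A the oxygens at C5 and C8 are para, and C8 is flanked by the methoxy carbon C7 and by C8a, which carries O1, so ring A is a masked 2,6-dioxygenated 1,4-benzoquinone.
In that quinone C8a is the β-carbon of the enones C8a=C4a–C5=O and C8a=C4a–C4=O and can exchange its methoxy group for the enol oxygen of the side chain.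
The oxidation that forms the quinone also marks O5 and O8 as the two future hydroxyls and leaves O7 methylated, so no methyl ether is cleaved by a Lewis acid.
No carbene, alkyne or benzannulation occurs, ring size fixes the direction of ring closure, and the route ends with a neutral hydrogenolysis.

Key step: step 3

Remark: the target has no stereocentre, so configuration is nowhere at issue; 2-(benzyloxy)-N-methoxy-N-methylacetamide is assumed to be a catalogue compound.

Step 1
Reactants: 1 1,2,3,5-tetramethoxybenzene; 2 2-(benzyloxy)-N-methoxy-N-methylacetamide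
Product: 4 2-(benzyloxy)-1-(2,3,4,6-tetramethoxyphenyl)ethan-1-one, via (2,3,4,6-tetramethoxyphenyl)lithium 3 (not isolated)
Conditions: n-BuLi (1.1 equiv), TMEDA (1.1 equiv), THF, 0 °C; then 2, −78 → 0 °C; aq. NH4Cl
Reagents that add atoms: none
Why: Directed ortho-lithiation at the only kind of ring hydrogen in 1 (C4 and C6 are equivalent, each between two methoxy groups) followed by Weinreb ketone synthesis, in which the chelated tetrahedral adduct should persist until work-up and so prevent over-addition.

Step 2
Reactants: 4 2-(benzyloxy)-1-(2,3,4,6-tetramethoxyphenyl)ethan-1-one; 5 benzoyl chloride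
Product: 6 2-(benzyloxy)-1-phenyl-3-(2,3,4,6-tetramethoxyphenyl)propane-1,3-dione
Conditions: MgBr2·OEt2 (2.5 equiv), i-Pr2NEt (3 equiv), 5 (1.2 equiv), CH2Cl2, 0 → 25 °C; 1 M HCl
Reagents that add atoms: none
Why: Soft enolisation and Claisen-type C-acylation, in which MgBr2 chelates the ketone and α-benzyloxy oxygens, i-Pr2NEt removes the acidified α-proton, the magnesium enolate is benzoylated on carbon and the product is held as its magnesium chelate against a second acylation; the new CH(OBn) centre is racemic and is lost on enolisation.

Step 3
Reactants: 6 2-(benzyloxy)-1-phenyl-3-(2,3,4,6-tetramethoxyphenyl)propane-1,3-dione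
Product: 8 3-(benzyloxy)-7-methoxy-2-phenyl-4H-chromene-4,5,8-trione, via acylquinone 7 (not isolated)
Conditions: (NH4)2Ce(NO3)6 (2.5 equiv), MeCN/H2O 4:1, 0 °C; extract into CH2Cl2; then NaOAc (0.3 equiv), MeCN, 25 °C
Reagents that add atoms: water, O
Why: Proposed new method: tetravalent cerium should oxidise the tetramethoxyarene of 6 by two electrons, water adding at the two methoxy-bearing carbons that become C5 and C8 and two molecules of methanol leaving, which is the known oxidative demethylation of para-dimethoxyarenes to 1,4-benzoquinones and gives acylquinone 7. In 7 the methoxy-bearing ring carbon next to the side chain (the later C8a) is the β-carbon of two enones at once, the ring C=O at C5 and the side-chain C=O at C4, so the enol oxygen on the phenyl-bearing carbon of the 2-benzyloxy-1,3-diketone should add there and expel methanol (addition–elimination at a vinylogous ester), which forms the O1–C8a bond. The closest known reactions are the exchange of quinone methoxy groups by oxygen and nitrogen nucleophiles and the cyclodehydration of 2-hydroxyaryl 1,3-diketones to flavones; ring C closes in the 6-endo-trig mode as a conjugate addition from the chelated Z-enol, which already holds the oxygen and the quinone on the same side of the C2=C3 bond. No stereocentre is formed, and the racemic centre of 6 becomes sp2. The step needs two regioselectivities: which methoxy pair is oxidised, secured because only one pair stands para, and which ring carbon takes O1, secured because only the later C8a is within reach for a six-membered ring while the C5 oxygen is locked as a quinone carbonyl, so the 5,6,7-isomer that a free 2,6-dihydroxyaryl ketone could give cannot arise. The C7 methoxy group, the second vinylogous ester, is out of reach of the enol and should survive the short, cold and weakly basic treatment.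

Step 4
Reactants: 8 3-(benzyloxy)-7-methoxy-2-phenyl-4H-chromene-4,5,8-trione; 9 butanoyl chloride
Product: 11 3-(benzyloxy)-5-hydroxy-7-methoxy-4-oxo-2-phenyl-4H-chromen-8-yl butanoate, via hydroquinone 10 (not isolated)
Conditions: Na2S2O4 (3 equiv), EtOAc/H2O, 25 °C, Ar; dry, evaporate; then 9 (1.05 equiv), pyridine (2 equiv), CH2Cl2, −20 → 0 °C
Reagents that add atoms: none
Why: Dithionite reduction of the quinone followed by chemoselective O-acylation (nucleophilic acyl substitution), in which the C5 hydroxyl of 10 is hydrogen-bonded to the C4 carbonyl and is the least nucleophilic oxygen of a flavone and O3 is a benzyl ether, so one equivalent of acid chloride should acylate only the C8 hydroxyl, while telescoping keeps the air-sensitive hydroquinone from reverting to 8.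

Step 5
Reactants: 11 3-(benzyloxy)-5-hydroxy-7-methoxy-4-oxo-2-phenyl-4H-chromen-8-yl butanoate
Product: 12 3,5-dihydroxy-7-methoxy-4-oxo-2-phenyl-4H-chromen-8-yl butanoate
Conditions: H2 (1 atm), Pd/C (10 wt% Pd on carbon), EtOAc, 25 °C
Reagents that add atoms: none
Why: Catalytic hydrogenolysis of the benzyl ether over zerovalent palladium in a non-nucleophilic solvent needs neither acid nor base, so the aryl butanoate, the C7 methyl ether and the pyranone C2=C3 bond should remain untouched, and the ester has no neighbouring free hydroxyl to migrate to.

**Compound list**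

1 | 1,2,3,5-tetramethoxybenzene | COc1cc(OC)c(OC)c(OC)c1 | starting material
2 | 2-(benzyloxy)-N-methoxy-N-methylacetamide | CON(C)C(=O)COCc1ccccc1 | starting material
3 | (2,3,4,6-tetramethoxyphenyl)lithium | [Li]c1c(OC)cc(OC)c(OC)c1OC | intermediate
4 | 2-(benzyloxy)-1-(2,3,4,6-tetramethoxyphenyl)ethan-1-one | COc1cc(OC)c(C(=O)COCc2ccccc2)c(OC)c1OC | intermediate
5 | benzoyl chloride | O=C(Cl)c1ccccc1 | starting material
6 | 2-(benzyloxy)-1-phenyl-3-(2,3,4,6-tetramethoxyphenyl)propane-1,3-dione (racemic, enolisable) | COc1cc(OC)c(C(=O)C(OCc2ccccc2)C(=O)c2ccccc2)c(OC)c1OC | intermediate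
7 | 2-(benzyloxy)-1-(2,4-dimethoxy-3,6-dioxocyclohexa-1,4-dien-1-yl)-3-phenylpropane-1,3-dione (racemic, enolisable) | COC1=CC(=O)C(C(=O)C(OCc2ccccc2)C(=O)c2ccccc2)=C(OC)C1=O | intermediate
8 | 3-(benzyloxy)-7-methoxy-2-phenyl-4H-chromene-4,5,8-trione | COC1=CC(=O)C2=C(OC(c3ccccc3)=C(OCc3ccccc3)C2=O)C1=O | intermediate
9 | butanoyl chloride | CCCC(=O)Cl | starting material
10 | 3-(benzyloxy)-5,8-dihydroxy-7-methoxy-2-phenyl-4H-chromen-4-one | COc1cc(O)c2c(=O)c(OCc3ccccc3)c(-c3ccccc3)oc2c1O | intermediate
11 | 3-(benzyloxy)-5-hydroxy-7-methoxy-4-oxo-2-phenyl-4H-chromen-8-yl butanoate | CCCC(=O)Oc1c(OC)cc(O)c2c(=O)c(OCc3ccccc3)c(-c3ccccc3)oc12 | intermediate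
12 | 3,5-dihydroxy-7-methoxy-4-oxo-2-phenyl-4H-chromen-8-yl butanoate | CCCC(=O)Oc1c(OC)cc(O)c2c(=O)c(O)c(-c3ccccc3)oc12 | target

Total step count: 5. Longest linear sequence: 5 steps (1 → 4 → 6 → 8 → 11 → 12).

Steps most likely to fail:

Step 3. Tetravalent cerium may oxidise the enolisable diketone as well as the arene, and hydrolysis of the quinone methoxy groups or electron transfer from the enolate to the acylquinone may compete with ring closure. The fallback, known chemistry throughout, sets out from 1 and comes back at 8; it closes ring C on a phenol first and unveils the quinone afterwards.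
- Friedel–Crafts acetylation of 1 (acetyl chloride, AlCl3, Et2O), with loss of the methyl group of the flanked ortho-methoxy group, should give 1-(2-hydroxy-3,4,6-trimethoxyphenyl)ethan-1-one F1.
- Claisen–Schmidt condensation with benzaldehyde (KOH, EtOH) should give (E)-1-(2-hydroxy-3,4,6-trimethoxyphenyl)-3-phenylprop-2-en-1-one F2.
- Algar–Flynn–Oyamada oxidation (H2O2, NaOH, MeOH, 0 °C, kept cold to hold back aurone formation) should give 3-hydroxy-5,7,8-trimethoxy-2-phenyl-4H-chromen-4-one F3.
- Benzylation (benzyl bromide, K2CO3, DMF) should give 3-(benzyloxy)-5,7,8-trimethoxy-2-phenyl-4H-chromen-4-one F4.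
- Oxidative demethylation of the para methoxy pair at C5 and C8 with (NH4)2Ce(NO3)6 in MeCN/H2O should then give 8.

Step 2. The hindered enolate may be benzoylated on oxygen, the diketone may be acylated a second time, or MgBr2 may cleave an ortho-methyl ether. The fallback sets out from 4 and comes back at 6; it replaces acylation by aldol addition and oxidation. The lithium enolate of 4 (LiN(SiMe3)2, THF, −78 °C) would be added to benzaldehyde to give 2-(benzyloxy)-3-hydroxy-3-phenyl-1-(2,3,4,6-tetramethoxyphenyl)propan-1-one F5 as a mixture of diastereomers, and Dess–Martin periodinane (CH2Cl2, 25 °C) would oxidise the mixture to 6.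

Step 4. The hydroquinone may be re-oxidised by air in the basic acylation medium, or both phenols may be acylated. The fallback sets out from 8 and comes back at 11; it over-acylates and then prunes. Reductive acylation of 8 (Zn dust, butanoic anhydride, pyridine, 25 °C) would give 3-(benzyloxy)-7-methoxy-4-oxo-2-phenyl-4H-chromene-5,8-diyl dibutanoate F6 without ever exposing the free hydroquinone. One equivalent of pyrrolidine (THF, −20 °C) should then cleave the C5 ester first, because its leaving group is the carbonyl-conjugated phenoxide and it has one ortho substituent where the C8 ester has two.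

Further compounds
F1 | step 3 | 1-(2-hydroxy-3,4,6-trimethoxyphenyl)ethan-1-one | COc1cc(OC)c(C(C)=O)c(O)c1OC
F2 | step 3 | (E)-1-(2-hydroxy-3,4,6-trimethoxyphenyl)-3-phenylprop-2-en-1-one | COc1cc(OC)c(C(=O)/C=C/c2ccccc2)c(O)c1OC
F3 | step 3 | 3-hydroxy-5,7,8-trimethoxy-2-phenyl-4H-chromen-4-one | COc1cc(OC)c2c(=O)c(O)c(-c3ccccc3)oc2c1OC
F4 | step 3 | 3-(benzyloxy)-5,7,8-trimethoxy-2-phenyl-4H-chromen-4-one | COc1cc(OC)c2c(=O)c(OCc3ccccc3)c(-c3ccccc3)oc2c1OC
F5 | step 2 | 2-(benzyloxy)-3-hydroxy-3-phenyl-1-(2,3,4,6-tetramethoxyphenyl)propan-1-one (mixture of racemic diastereomers) | COc1cc(OC)c(C(=O)C(OCc2ccccc2)C(O)c2ccccc2)c(OC)c1OC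
F6 | step 4 | 3-(benzyloxy)-7-methoxy-4-oxo-2-phenyl-4H-chromene-5,8-diyl dibutanoate | CCCC(=O)Oc1cc(OC)c(OC(=O)CCC)c2oc(-c3ccccc3)c(OCc3ccccc3)c(=O)c12
A1 | direct plan | ethyl 5-(benzyloxy)-4-oxo-6-phenyl-4H-pyran-3-carboxylate | CCOC(=O)c1coc(-c2ccccc2)c(OCc2ccccc2)c1=O
A2 | direct plan | pentacarbonyl{[5-(benzyloxy)-4-oxo-6-phenyl-4H-pyran-3-yl](methoxy)methylidene}chromium | COC(c1coc(-c2ccccc2)c(OCc2ccccc2)c1=O)=[Cr](=C=O)(=C=O)(=C=O)(=C=O)=C=O
A3 | direct plan | 3-(benzyloxy)-8-hydroxy-5,7-dimethoxy-2-phenyl-4H-chromen-4-one | COc1cc(OC)c2c(=O)c(OCc3ccccc3)c(-c3ccccc3)oc2c1O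
A4 | direct plan | 3-(benzyloxy)-5,7-dimethoxy-4-oxo-2-phenyl-4H-chromen-8-yl butanoate | CCCC(=O)Oc1c(OC)cc(OC)c2c(=O)c(OCc3ccccc3)c(-c3ccccc3)oc12
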